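**Retrosynthetic overview**
- Target ⇐ fluoride-mediated removal of one silyl ether and one 2-(trimethylsilyl)ethyl ester; C12–C13 ⇐ Pd-catalysed Negishi coupling of a bicyclic primary alkylzinc with a (Z)-β-iodo enoate (fragment C, from propargyl alcohol and CO2).
- Decalin ⇐ acyclic (R)-silyloxy triene in one cobalt-catalysed, HAT-initiated cationic bicyclisation: ring A closes first (C4–C5), ring B second (C9–C10). A (Z)-allylsilane ends the cascade as the C8 exocyclic methylene, and the equatorial C2 silyl ether fixes C5, C9 and C10.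
- Triene ⇐ C5–C6 by Pd-catalysed Negishi coupling of (E)-alkenyl iodide fragment A with alkylzinc fragment B.
- Fragment A ⇐ (R)-epichlorohydrin, isopropenyl Grignard and acetylide, then Zr-catalysed methylalumination/iodination. Fragment B ⇐ 2,3-dihydrofuran by α-lithiation/alkylation and Ni-catalysed C–O coupling with Me3SiCH2MgCl, which sets the (Z)-allylsilane.

Assumption: the target is read as the ent-labdane (2R,5R,9R,10R,13E; labdane numbering is used in the comments), and (R)-epichlorohydrin, the Grignard solutions and lithium acetylide–ethylenediamine are bought.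

**Fragment A (steps 1–4)**

Step 1
Reactants: 1 (R)-epichlorohydrin; 2 isopropenylmagnesium bromide
Product: 3 (2R)-1-chloro-4-methylpent-4-en-2-ol
Conditions: CuI (10 mol %), THF, −40 → −20 °C; aq. NH4Cl
Reagents that add atoms: none
Why: Copper-catalysed Grignard opening of the epoxide at its CH2 terminus; the carbinol centre (future C2) comes unchanged from the chiral pool.

Step 2
Reactants: 3 (2R)-1-chloro-4-methylpent-4-en-2-ol; 4 lithium acetylide–ethylenediamine complex
Product: 6 (4R)-6-methylhept-6-en-1-yn-4-ol, via (2R)-2-(2-methylallyl)oxirane 5 (not isolated)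
Conditions: 4 (3 equiv), DMSO, 0 °C → rt
Reagents that add atoms: none
Why: Base-induced Williamson closure to the terminal epoxide, then SN2 opening by acetylide at the CH2 carbon; the C–O bond of the stereocentre is never broken.

Step 3
Reactants: 6 (4R)-6-methylhept-6-en-1-yn-4-ol
Product: 7 tert-butyldimethyl{[(4R)-6-methylhept-6-en-1-yn-4-yl]oxy}silane
Conditions: TBSCl, imidazole, DMF, rt
Reagents that add atoms: tert-butyldimethylsilyl chloride, CC(C)(C)[Si](C)(C)Cl
Why: Standard imidazole-promoted silylation gives a non-participating ether that later serves as the stereocontrol element.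

Step 4
Reactants: 7 tert-butyldimethyl{[(4R)-6-methylhept-6-en-1-yn-4-yl]oxy}silane
Product: 9 tert-butyl{[(1E,4R)-1-iodo-2,6-dimethylhepta-1,6-dien-4-yl]oxy}dimethylsilane, via alkenyldimethylalane 8 (not isolated)
Conditions: AlMe3 (2.5 equiv), Cp2ZrCl2 (0.25 equiv), CH2Cl2, 0 °C → rt; then I2, THF, −30 → 0 °C
Reagents that add atoms: trimethylaluminium, C[Al](C)C; iodine, [I][I]
Why: Negishi zirconium-catalysed methylalumination adds Me and Al syn to the terminal alkyne only (Al on the terminal carbon), and iodinolysis with retention gives the (E)-iodide; the 1,1-disubstituted alkene and the stereocentre are untouched.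

**Fragment B (steps 5–10)**

Step 5
Reactants: 10 2-iodoethanol
Product: 11 tert-butyl(2-iodoethoxy)dimethylsilane
Conditions: TBSCl, imidazole, CH2Cl2, 0 °C → rt
Reagents that add atoms: tert-butyldimethylsilyl chloride, CC(C)(C)[Si](C)(C)Cl
Why: Routine silylation of the primary alcohol masks the future C6 oxygen.

Step 6
Reactants: 12 2,3-dihydrofuran; 11 tert-butyl(2-iodoethoxy)dimethylsilane
Product: 14 tert-butyl[2-(4,5-dihydrofuran-2-yl)ethoxy]dimethylsilane, via 5-lithio-2,3-dihydrofuran 13 (not isolated)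
Conditions: t-BuLi, THF/pentane, −78 → 0 °C; then 11, DMPU, −30 °C → rt
Reagents that add atoms: tert-butyllithium, [Li]C(C)(C)C (in 13 only)
Why: α-Lithiation of the cyclic enol ether at the vinylic O–CH carbon, then SN2 alkylation with the primary iodide.

Step 7
Reactants: 14 tert-butyl[2-(4,5-dihydrofuran-2-yl)ethoxy]dimethylsilane; 15 (trimethylsilyl)methylmagnesium chloride
Product: 16 (3Z)-6-[(tert-butyldimethylsilyl)oxy]-4-[(trimethylsilyl)methyl]hex-3-en-1-ol
Conditions: NiCl2(PPh3)2 (5 mol %), 15 (3 equiv), toluene, 80 °C; aq. NH4Cl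
Reagents that add atoms: none
Why: Nickel-catalysed Kumada-type coupling at the enol-ether C–O bond (Wenkert reaction) goes with retention at the alkene carbon, so CH2SiMe3 takes the place of the ring oxygen cis to the hydroxyethyl arm and the (Z)-allylsilane forms as a single isomer.

Step 8
Reactants: 16 (3Z)-6-[(tert-butyldimethylsilyl)oxy]-4-[(trimethylsilyl)methyl]hex-3-en-1-ol
Product: 17 tert-butyl{[(3Z)-6-chloro-3-[(trimethylsilyl)methyl]hex-3-en-1-yl]oxy}dimethylsilane
Conditions: PPh3, CCl4, CH2Cl2, 0 → 40 °C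
Reagents that add atoms: tetrachloromethane, ClC(Cl)(Cl)Cl
Why: Appel chlorination converts the primary alcohol to the chloride (future C12) under neutral conditions that spare the allylsilane and the silyl ether.

Step 9
Reactants: 17 tert-butyl{[(3Z)-6-chloro-3-[(trimethylsilyl)methyl]hex-3-en-1-yl]oxy}dimethylsilane
Product: 18 (3Z)-6-chloro-3-[(trimethylsilyl)methyl]hex-3-en-1-ol
Conditions: PPTS (10 mol %), MeOH, rt
Reagents that add atoms: none
Why: Mild acid-catalysed methanolysis removes the primary silyl ether without protodesilylating the allylsilane.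

Step 10
Reactants: 18 (3Z)-6-chloro-3-[(trimethylsilyl)methyl]hex-3-en-1-ol
Product: 20 [(2Z)-5-chloro-2-(2-iodoethyl)pent-2-en-1-yl]trimethylsilane, via methanesulfonate ester 19 (not isolated)
Conditions: MsCl, Et3N, CH2Cl2, 0 °C; then NaI, acetone, rt
Reagents that add atoms: methanesulfonyl chloride, CS(=O)(=O)Cl (in 19 only); sodium iodide, [Na+].[I-]
Why: Mesylation and Finkelstein SN2 displacement give the primary iodide without free iodine (which would attack the allylsilane); the primary chloride exchanges far more slowly.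

**Fragment C (steps 11–14)**

Step 11
Reactants: 21 prop-2-yn-1-ol
Product: 23 4-hydroxybut-2-ynoic acid, via bis(bromomagnesium) salt 22 (not isolated)
Conditions: EtMgBr (2.2 equiv), THF, 0 → 40 °C; CO2 (1 atm), 0 °C → rt; aq. HCl
Reagents that add atoms: ethylmagnesium bromide, CC[Mg]Br (in 22 only); carbon dioxide, O=C=O
Why: Double deprotonation gives the alkynyl Grignard, which is carboxylated by CO2.

Step 12
Reactants: 23 4-hydroxybut-2-ynoic acid
Product: 24 4-(acetyloxy)but-2-ynoic acid
Conditions: Ac2O, pyridine, CH2Cl2, 0 °C → rt; then H2O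
Reagents that add atoms: acetic anhydride, CC(=O)OC(C)=O
Why: O-Acetylation of the primary alcohol; any mixed anhydride at the acid is hydrolysed on aqueous work-up.

Step 13
Reactants: 24 4-(acetyloxy)but-2-ynoic acid
Product: 25 2-(trimethylsilyl)ethyl 4-(acetyloxy)but-2-ynoate
Conditions: Me3SiCH2CH2OH, DCC, DMAP (5 mol %), CH2Cl2, 0 °C
Reagents that add atoms: 2-(trimethylsilyl)ethanol, C[Si](C)(C)CCO
Why: Steglich esterification installs a fluoride-labile ester that can later be cleaved without touching the acetate.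

Step 14
Reactants: 25 2-(trimethylsilyl)ethyl 4-(acetyloxy)but-2-ynoate
Product: 26 2-(trimethylsilyl)ethyl (2Z)-4-(acetyloxy)-3-iodobut-2-enoate
Conditions: NaI, AcOH, 70 °C
Reagents that add atoms: sodium iodide, [Na+].[I-]
Why: Conjugate hydroiodination of the ynoate (iodide to the β-carbon, anti protonation) gives the (Z)-β-iodo enoate, with iodine cis to the ester and the acetoxymethyl group trans to it.

**Union and endgame (steps 15–18)**

Step 15
Reactants: 20 [(2Z)-5-chloro-2-(2-iodoethyl)pent-2-en-1-yl]trimethylsilane; 9 tert-butyl{[(1E,4R)-1-iodo-2,6-dimethylhepta-1,6-dien-4-yl]oxy}dimethylsilane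
Product: 28 tert-butyl{[(4R,6E,10Z)-13-chloro-2,6-dimethyl-10-[(trimethylsilyl)methyl]trideca-1,6,10-trien-4-yl]oxy}dimethylsilane, via alkylzinc iodide 27 (not isolated)
Conditions: Zn dust (BrCH2CH2Br/TMSCl-activated), LiCl, THF, 30 °C; then 9, Pd(PPh3)4 (5 mol %), THF, 40 °C
Reagents that add atoms: zinc, [Zn] (in 27 only)
Why: Zinc insertion into the primary iodide and Negishi coupling with the alkenyl iodide form C5–C6 with retention of the (E)-geometry; alkyl chloride, allylsilane and silyl ether are inert.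

Step 16
Reactants: 28 tert-butyl{[(4R,6E,10Z)-13-chloro-2,6-dimethyl-10-[(trimethylsilyl)methyl]trideca-1,6,10-trien-4-yl]oxy}dimethylsilane
Product: 29 tert-butyl{[(2R,4aR,8R,8aR)-8-(2-chloroethyl)-4,4,8a-trimethyl-7-methylidenedecahydronaphthalen-2-yl]oxy}dimethylsilane
Conditions: Co(C36H52N2O2) [cobalt N,N'-bis(3,5-di-tert-butylsalicylidene)-1,2-cyclohexanediaminate, divalent cobalt] (5 mol %), 1-fluoro-2,4,6-trimethylpyridinium tetrafluoroborate (1.1 equiv), PhSiH3 (1.05 equiv, slow addition), (CF3)2CHOH/CH2Cl2 1:3, −20 → 0 °C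
Reagents that add atoms: none
Why: Proposed new method: the cobalt hydride formed from the cobalt salen complex, the N-fluoropyridinium oxidant and PhSiH3 gives a hydrogen atom only to the 1,1-disubstituted alkene (trisubstituted alkenes and the allylsilane are much slower HAT acceptors); the tertiary C4 radical is oxidised through an alkylcobalt species to the cation, which cyclises through a chair–chair transition state (ring A, then ring B) in which the (E)-C5=C10 alkene gives the trans ring fusion, the (Z)-allylsilane puts C11 equatorial and loses Me3Si+ from the β-silyl cation to leave only the exocyclic C8 methylene, and the C2 silyloxy group sits equatorial to avoid the two syn-axial methyl groups and so sets C5, C9 and C10 relative to C2; the closest known reactions are cobalt–salen/N-fluoropyridinium/silane HAT radical–polar crossover hydrofunctionalisations, HAT-initiated polyene cyclisations that end on arenes, and acid-induced allylsilane-terminated polyene cyclisations, while allylsilane termination and remote silyloxy control under HAT initiation have not been shown.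

Step 17
Reactants: 29 tert-butyl{[(2R,4aR,8R,8aR)-8-(2-chloroethyl)-4,4,8a-trimethyl-7-methylidenedecahydronaphthalen-2-yl]oxy}dimethylsilane; 26 2-(trimethylsilyl)ethyl (2Z)-4-(acetyloxy)-3-iodobut-2-enoate
Product: 32 2-(trimethylsilyl)ethyl (2E)-3-[(acetyloxy)methyl]-5-[(1R,4aR,7R,8aR)-7-[(tert-butyldimethylsilyl)oxy]-5,5,8a-trimethyl-2-methylidenedecahydronaphthalen-1-yl]pent-2-enoate, via alkylmagnesium chloride 30 (not isolated), via alkylzinc chloride 31 (not isolated)
Conditions: Mg (BrCH2CH2Br-activated), THF, 55 °C; ZnCl2, THF, 0 °C; then 26, Pd(PPh3)4 (5 mol %), THF, rt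
Reagents that add atoms: magnesium, [Mg] (in 30 only); zinc dichloride, Cl[Zn]Cl (in 31 only)
Why: Grignard formation, transmetalation to zinc and Negishi coupling with retention of the iodide geometry form C12–C13 with C12 cis to the ester (13E); the alkylzinc tolerates ester and acetate, and oxidative addition into the activated C–I bond is much faster than ionisation of the allylic acetate.

Step 18
Reactants: 32 2-(trimethylsilyl)ethyl (2E)-3-[(acetyloxy)methyl]-5-[(1R,4aR,7R,8aR)-7-[(tert-butyldimethylsilyl)oxy]-5,5,8a-trimethyl-2-methylidenedecahydronaphthalen-1-yl]pent-2-enoate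
Product: 33 (2E)-3-[(acetyloxy)methyl]-5-[(1R,4aR,7R,8aR)-7-hydroxy-5,5,8a-trimethyl-2-methylidenedecahydronaphthalen-1-yl]pent-2-enoic acid
Conditions: tris(dimethylamino)sulfonium difluorotrimethylsilicate (TASF, 3 equiv), DMF, 0 °C → rt; then dil. HCl to pH 3
Reagents that add atoms: none
Why: Fluoride cleaves the silyl ether and fragments the 2-(trimethylsilyl)ethyl ester (β-elimination to ethene) under non-basic conditions that leave the allylic acetate, the exocyclic alkene and all stereocentres untouched.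

**Compound list**

1 | (R)-epichlorohydrin, (2R)-2-(chloromethyl)oxirane | ClC[C@H]1CO1 | starting material
2 | isopropenylmagnesium bromide | CC(=C)[Mg]Br | starting material
3 | (2R)-1-chloro-4-methylpent-4-en-2-ol | C=C(C)C[C@@H](O)CCl | intermediate
4 | lithium acetylide–ethylenediamine complex | [Li]C#C.NCCN | starting material
5 | (2R)-2-(2-methylprop-2-en-1-yl)oxirane | C=C(C)C[C@@H]1CO1 | intermediate (not isolated)
6 | (4R)-6-methylhept-6-en-1-yn-4-ol | C=C(C)C[C@@H](O)CC#C | intermediate
7 | tert-butyldimethyl{[(4R)-6-methylhept-6-en-1-yn-4-yl]oxy}silane | C=C(C)C[C@@H](O[Si](C)(C)C(C)(C)C)CC#C | intermediate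
8 | {(1E,4R)-4-[(tert-butyldimethylsilyl)oxy]-2,6-dimethylhepta-1,6-dien-1-yl}dimethylalane | C=C(C)C[C@@H](O[Si](C)(C)C(C)(C)C)C/C(C)=C/[Al](C)C | intermediate (not isolated)
9 | tert-butyl{[(1E,4R)-1-iodo-2,6-dimethylhepta-1,6-dien-4-yl]oxy}dimethylsilane | C=C(C)C[C@@H](O[Si](C)(C)C(C)(C)C)C/C(C)=C/I | intermediate
10 | 2-iodoethanol | OCCI | starting material
11 | tert-butyl(2-iodoethoxy)dimethylsilane | CC(C)(C)[Si](C)(C)OCCI | intermediate
12 | 2,3-dihydrofuran | C1CC=CO1 | starting material
13 | 5-lithio-2,3-dihydrofuran | [Li]C1=CCCO1 | intermediate (not isolated)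
14 | tert-butyl[2-(4,5-dihydrofuran-2-yl)ethoxy]dimethylsilane | CC(C)(C)[Si](C)(C)OCCC1=CCCO1 | intermediate
15 | (trimethylsilyl)methylmagnesium chloride | C[Si](C)(C)C[Mg]Cl | starting material
16 | (3Z)-6-[(tert-butyldimethylsilyl)oxy]-4-[(trimethylsilyl)methyl]hex-3-en-1-ol | CC(C)(C)[Si](C)(C)OCC/C(C[Si](C)(C)C)=C/CCO | intermediate
17 | tert-butyl{[(3Z)-6-chloro-3-[(trimethylsilyl)methyl]hex-3-en-1-yl]oxy}dimethylsilane | CC(C)(C)[Si](C)(C)OCC/C(C[Si](C)(C)C)=C/CCCl | intermediate
18 | (3Z)-6-chloro-3-[(trimethylsilyl)methyl]hex-3-en-1-ol | OCC/C(C[Si](C)(C)C)=C/CCCl | intermediate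
19 | (3Z)-6-chloro-3-[(trimethylsilyl)methyl]hex-3-en-1-yl methanesulfonate | CS(=O)(=O)OCC/C(C[Si](C)(C)C)=C/CCCl | intermediate (not isolated)
20 | [(2Z)-5-chloro-2-(2-iodoethyl)pent-2-en-1-yl]trimethylsilane | ICC/C(C[Si](C)(C)C)=C/CCCl | intermediate
21 | prop-2-yn-1-ol | C#CCO | starting material
22 | bromomagnesium 3-(bromomagnesio)prop-2-yn-1-olate | Br[Mg]C#CCO[Mg]Br | intermediate (not isolated)
23 | 4-hydroxybut-2-ynoic acid | OCC#CC(=O)O | intermediate
24 | 4-(acetyloxy)but-2-ynoic acid | CC(=O)OCC#CC(=O)O | intermediate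
25 | 2-(trimethylsilyl)ethyl 4-(acetyloxy)but-2-ynoate | CC(=O)OCC#CC(=O)OCC[Si](C)(C)C | intermediate
26 | 2-(trimethylsilyl)ethyl (2Z)-4-(acetyloxy)-3-iodobut-2-enoate | CC(=O)OC/C(I)=C/C(=O)OCC[Si](C)(C)C | intermediate
27 | {(3Z)-6-chloro-3-[(trimethylsilyl)methyl]hex-3-en-1-yl}zinc iodide | I[Zn]CC/C(C[Si](C)(C)C)=C/CCCl | intermediate (not isolated)
28 | tert-butyl{[(4R,6E,10Z)-13-chloro-2,6-dimethyl-10-[(trimethylsilyl)methyl]trideca-1,6,10-trien-4-yl]oxy}dimethylsilane | C=C(C)C[C@@H](O[Si](C)(C)C(C)(C)C)C/C(C)=C/CC/C(C[Si](C)(C)C)=C/CCCl | intermediate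
29 | tert-butyl{[(2R,4aR,8R,8aR)-8-(2-chloroethyl)-4,4,8a-trimethyl-7-methylidenedecahydronaphthalen-2-yl]oxy}dimethylsilane | C=C1CC[C@@H]2C(C)(C)C[C@@H](O[Si](C)(C)C(C)(C)C)C[C@@]2(C)[C@@H]1CCCl | intermediate
30 | {2-[(1R,4aR,7R,8aR)-7-[(tert-butyldimethylsilyl)oxy]-5,5,8a-trimethyl-2-methylidenedecahydronaphthalen-1-yl]ethyl}magnesium chloride | C=C1CC[C@@H]2C(C)(C)C[C@@H](O[Si](C)(C)C(C)(C)C)C[C@@]2(C)[C@@H]1CC[Mg]Cl | intermediate (not isolated)
31 | {2-[(1R,4aR,7R,8aR)-7-[(tert-butyldimethylsilyl)oxy]-5,5,8a-trimethyl-2-methylidenedecahydronaphthalen-1-yl]ethyl}zinc chloride | C=C1CC[C@@H]2C(C)(C)C[C@@H](O[Si](C)(C)C(C)(C)C)C[C@@]2(C)[C@@H]1CC[Zn]Cl | intermediate (not isolated)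
32 | 2-(trimethylsilyl)ethyl (2E)-3-[(acetyloxy)methyl]-5-[(1R,4aR,7R,8aR)-7-[(tert-butyldimethylsilyl)oxy]-5,5,8a-trimethyl-2-methylidenedecahydronaphthalen-1-yl]pent-2-enoate | C=C1CC[C@@H]2C(C)(C)C[C@@H](O[Si](C)(C)C(C)(C)C)C[C@@]2(C)[C@@H]1CC/C(=C\C(=O)OCC[Si](C)(C)C)COC(C)=O | intermediate
33 | (2E)-3-[(acetyloxy)methyl]-5-[(1R,4aR,7R,8aR)-7-hydroxy-5,5,8a-trimethyl-2-methylidenedecahydronaphthalen-1-yl]pent-2-enoic acid (CNP0292310.2) | C=C1CC[C@@H]2C(C)(C)C[C@@H](O)C[C@@]2(C)[C@@H]1CC/C(=C\C(=O)O)COC(C)=O | target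

**Step count and risks**

Total step count: 18. Longest linear sequence: 10 steps (steps 5–10, then 15–18); fragment A adds 4 steps and fragment C adds 4 steps in parallel.

The three steps most likely to fail:

- **Step 16 (the new reaction).** The main danger is that the cobalt hydride also attacks the exocyclic methylene of 29, which is another 1,1-disubstituted alkene; this would isomerise or hydrofunctionalise the product. Limiting silane and low temperature are the only controls. A second danger is attack of the N–F oxidant on the allylsilane. The fallback uses known chemistry, sets out from 28 and comes back at 29. Cobalt-catalysed Markovnikov hydrochlorination of the 1,1-disubstituted alkene (Co(BF4)2·6H2O with a salicylaldimine ligand, TsCl, PhSiH3, EtOH, rt) gives tert-butyl{[(4S,6E,10Z)-2,13-dichloro-2,6-dimethyl-10-[(trimethylsilyl)methyl]trideca-6,10-dien-4-yl]oxy}dimethylsilane F1. Ionisation of this tertiary chloride with SnCl4 (CH2Cl2, −78 °C) then runs a classical Lewis-acid cation–olefin bicyclisation with allylsilane termination to 29. The stereocontrol is the same chair–chair, equatorial-silyloxy model, and no hydride source is present once the exocyclic alkene exists.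

- **Step 17.** Magnesium insertion into the chloride may be sluggish, and palladium could ionise the allylic acetate of 26 or 32. The fallback sets out from 29 and comes back at 32; it builds the enoate on the decalin by carbometalation instead of bringing it in by cross-coupling.
  - Displacement of chloride with 4 (DMSO, rt to 40 °C) gives tert-butyl{[(2R,4aR,8R,8aR)-8-(but-3-yn-1-yl)-4,4,8a-trimethyl-7-methylidenedecahydronaphthalen-2-yl]oxy}dimethylsilane F2.
  - n-BuLi (THF, −78 °C) gives its lithium acetylide F3, which is acylated with 2-(trimethylsilyl)ethyl chloroformate to the pent-2-ynoate F4.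
  - The organocopper reagent made from tributyl{[(4-methoxybenzyl)oxy]methyl}stannane, n-BuLi and CuBr·SMe2 adds syn across the ynoate at −78 °C to give the alkenylcopper adduct F5. Quenching with aq. NH4Cl gives the (2E)-3-{[(4-methoxybenzyl)oxy]methyl}pent-2-enoate F6, with C12 cis to the ester as in 32.
  - DDQ (CH2Cl2/pH 7 buffer) frees the (2E)-3-(hydroxymethyl)pent-2-enoate F7, and Ac2O/pyridine returns to 32.

- **Step 7.** The Ni-catalysed C–O coupling defines the allylsilane geometry; it could stall with the silylmethyl Grignard reagent or open the ring reductively. The fallback sets out from 11 and comes back at 16, using alkyne carbometalation instead of enol-ether coupling. Alkylation of 4 with 11 (DMSO, rt) gives tert-butyl(but-3-yn-1-yloxy)dimethylsilane F8. The silylmethylcopper reagent from 15 and CuBr·SMe2 (Et2O, −20 °C) adds syn across the terminal alkyne, with copper on the terminal carbon (Normant carbocupration), to give {(1Z)-4-[(tert-butyldimethylsilyl)oxy]-2-[(trimethylsilyl)methyl]but-1-en-1-yl}copper F9. Trapping in the same flask with oxirane, with retention, gives 16.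

Further compounds
F1 | step 16 | tert-butyl{[(4S,6E,10Z)-2,13-dichloro-2,6-dimethyl-10-[(trimethylsilyl)methyl]trideca-6,10-dien-4-yl]oxy}dimethylsilane | CC(C)(Cl)C[C@@H](O[Si](C)(C)C(C)(C)C)C/C(C)=C/CC/C(C[Si](C)(C)C)=C/CCCl
F2 | step 17 | tert-butyl{[(2R,4aR,8R,8aR)-8-(but-3-yn-1-yl)-4,4,8a-trimethyl-7-methylidenedecahydronaphthalen-2-yl]oxy}dimethylsilane | C=C1CC[C@@H]2C(C)(C)C[C@@H](O[Si](C)(C)C(C)(C)C)C[C@@]2(C)[C@@H]1CCC#C
F3 | step 17 | {4-[(1R,4aR,7R,8aR)-7-[(tert-butyldimethylsilyl)oxy]-5,5,8a-trimethyl-2-methylidenedecahydronaphthalen-1-yl]but-1-yn-1-yl}lithium | C=C1CC[C@@H]2C(C)(C)C[C@@H](O[Si](C)(C)C(C)(C)C)C[C@@]2(C)[C@@H]1CCC#C[Li]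
F4 | step 17 | 2-(trimethylsilyl)ethyl 5-[(1R,4aR,7R,8aR)-7-[(tert-butyldimethylsilyl)oxy]-5,5,8a-trimethyl-2-methylidenedecahydronaphthalen-1-yl]pent-2-ynoate | C=C1CC[C@@H]2C(C)(C)C[C@@H](O[Si](C)(C)C(C)(C)C)C[C@@]2(C)[C@@H]1CCC#CC(=O)OCC[Si](C)(C)C
F5 | step 17 | 2-(trimethylsilyl)ethyl (2Z)-2-cuprio-5-[(1R,4aR,7R,8aR)-7-[(tert-butyldimethylsilyl)oxy]-5,5,8a-trimethyl-2-methylidenedecahydronaphthalen-1-yl]-3-{[(4-methoxybenzyl)oxy]methyl}pent-2-enoate | C=C1CC[C@@H]2C(C)(C)C[C@@H](O[Si](C)(C)C(C)(C)C)C[C@@]2(C)[C@@H]1CC/C(COCc1ccc(OC)cc1)=C(/[Cu])C(=O)OCC[Si](C)(C)C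
F6 | step 17 | 2-(trimethylsilyl)ethyl (2E)-5-[(1R,4aR,7R,8aR)-7-[(tert-butyldimethylsilyl)oxy]-5,5,8a-trimethyl-2-methylidenedecahydronaphthalen-1-yl]-3-{[(4-methoxybenzyl)oxy]methyl}pent-2-enoate | C=C1CC[C@@H]2C(C)(C)C[C@@H](O[Si](C)(C)C(C)(C)C)C[C@@]2(C)[C@@H]1CC/C(=C\C(=O)OCC[Si](C)(C)C)COCc1ccc(OC)cc1
F7 | step 17 | 2-(trimethylsilyl)ethyl (2E)-5-[(1R,4aR,7R,8aR)-7-[(tert-butyldimethylsilyl)oxy]-5,5,8a-trimethyl-2-methylidenedecahydronaphthalen-1-yl]-3-(hydroxymethyl)pent-2-enoate | C=C1CC[C@@H]2C(C)(C)C[C@@H](O[Si](C)(C)C(C)(C)C)C[C@@]2(C)[C@@H]1CC/C(=C\C(=O)OCC[Si](C)(C)C)CO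
F8 | step 7 | tert-butyl(but-3-yn-1-yloxy)dimethylsilane | C#CCCO[Si](C)(C)C(C)(C)C
F9 | step 7 | {(1Z)-4-[(tert-butyldimethylsilyl)oxy]-2-[(trimethylsilyl)methyl]but-1-en-1-yl}copper | CC(C)(C)[Si](C)(C)OCC/C(C[Si](C)(C)C)=C/[Cu]
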